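**Strategy.** The quinone ring is the bis-enol tautomer of a cyclohexane-1,2,4,5-tetraone and is therefore read as a head-to-tail pair of two α-keto-acid units, C1(=O)–C2(OH)–C3(nonadecyl) and C4(=O)–C5(OMe)–C6(H). The key step joins them in one flask by a crossed Claisen acylation (C3–C4) and a Dieckmann closure (C6–C1), which gives the ring at the quinone oxidation level without an oxidant. The precursors are the potassium enolate of ethyl 2-oxodocosanoate, which carries C1–C3 and the whole side chain, and the silyl enol ether of methyl pyruvate, whose ketone is unmasked only by the methoxide that the first acylation expels. Acid-catalysed etherification of the unhindered C5 hydroxyl completes the target.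

Key step: step 2

Remark on the chemistry: the trimethylsilyl enol ether of methyl pyruvate is taken as a purchased reagent. Ring atoms are numbered as in 2-hydroxy-5-methoxy-3-nonadecylcyclohexa-2,5-diene-1,4-dione (C1 and C4 carbonyls, C2 hydroxyl, C3 nonadecyl, C5 methoxy, C6 hydrogen).

**Step 1**
Reactants: 1 1-bromoeicosane; 2 diethyl oxalate
Product: 4 ethyl 2-oxodocosanoate, via eicosylmagnesium bromide 3 (not isolated)
Conditions: Mg turnings, I2 (cat.), THF, 50 °C; then added slowly to 2 (2.5 equiv), THF/Et2O, −78 °C; 1 M HCl
Reagents that add atoms: none
Why: Grignard acylation of a dialkyl oxalate, in which inverse addition into excess oxalate at −78 °C should hold the reaction at monoaddition and give the α-keto ester.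

**Step 2**
Reactants: 4 ethyl 2-oxodocosanoate; 5 methyl 2-(trimethylsilyloxy)acrylate
Product: 10 2,5-dihydroxy-3-nonadecyl-1,4-benzoquinone, via potassium enolate 6 (not isolated), via silyl-masked triketo ester enolate 7 (not isolated), via open-chain dienolate 8 (not isolated), via dipotassium quinone salt 9 (not isolated)
Conditions: 4 added to KN(SiMe3)2 (2.2 equiv), THF, −78 °C; then 5 (1.3 equiv), −78 to 50 °C; 1 M HCl
Reagents that add atoms: none
Why: Proposed new method: enolate 6 should acylate at C3 on the ester carbonyl C4 of 5 to give 7 and potassium methoxide (crossed Claisen, bond C3–C4); the methoxide then removes the trimethylsilyl group as MeOSiMe3 and so unveils the C6 enolate in 8 only after the cross bond exists, and C6 attacks the ethyl ester carbon C1 (Dieckmann, bond C6–C1) with loss of ethoxide to give 9, a doubly vinylogous carboxylate that acts as the thermodynamic sink and to which reversible O-acylation products should drain. The closest known reaction types are the base-mediated head-to-tail double Claisen self-condensation of α-keto esters and oxalyl esters to 3,6-disubstituted 2,5-dihydroxy-1,4-benzoquinones, the succinylsuccinate synthesis and the alkoxide cleavage of trimethylsilyl enol ethers to metal enolates; the crossed pairing and the silyl relay are new. The carbocycle closes in a 6-(enolendo)-exo-trig mode. No stereocentre is formed. The step needs cross- over homo-condensation and attack at the ester carbonyl of 5 over aldol addition or conjugate addition at C6: 4 is present only as its enolate and 5 only as a masked electrophile that cannot enolise, no free ketone exists before ring closure, and the silyloxy donor turns C6 into an enol ether carbon of low acceptor character.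

**Step 3**
Reactants: 10 2,5-dihydroxy-3-nonadecyl-1,4-benzoquinone
Product: 11 Irisoquin C (2-hydroxy-5-methoxy-3-nonadecyl-1,4-benzoquinone)
Conditions: MeOH/CH2Cl2 (1:1), H2SO4 (cat.), 23 °C, stopped when 10 is consumed
Reagents that add atoms: methanol, CO
Why: Fischer-type etherification of a vinylogous carboxylic acid (addition of methanol to the protonated quinone, loss of water), which should take place at the C5 hydroxyl flanked by C6–H, because the C2 hydroxyl is shielded by the nonadecyl chain at C3 and its ether would be twisted out of conjugation.

**Compound list**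
1 | 1-bromoeicosane | CCCCCCCCCCCCCCCCCCCCBr | starting material
2 | diethyl oxalate | CCOC(=O)C(=O)OCC | starting material
3 | eicosylmagnesium bromide | CCCCCCCCCCCCCCCCCCCC[Mg]Br | intermediate
4 | ethyl 2-oxodocosanoate | CCCCCCCCCCCCCCCCCCCCC(=O)C(=O)OCC | intermediate
5 | methyl 2-(trimethylsilyloxy)acrylate (methyl 2-[(trimethylsilyl)oxy]prop-2-enoate) | C=C(O[Si](C)(C)C)C(=O)OC | starting material
6 | potassium (Z)-1-ethoxy-1-oxodocos-2-en-2-olate (potassium enolate of 4) | CCCCCCCCCCCCCCCCCCC/C=C(\[O-])C(=O)OCC.[K+] | intermediate
7 | potassium enolate of ethyl 3-nonadecyl-2,4-dioxo-5-(trimethylsilyloxy)hex-5-enoate, EtO2C–C(=O)–C(C19H39)=C(OK)–C(OSiMe3)=CH2 (one resonance form, enolate geometry not defined) | CCCCCCCCCCCCCCCCCCCC(=C([O-])C(=C)O[Si](C)(C)C)C(=O)C(=O)OCC.[K+] | intermediate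
8 | dipotassium dienolate of ethyl 3-nonadecyl-2,4,5-trioxohexanoate, EtO2C–C(=O)–C(C19H39)=C(OK)–C(OK)=CH2 (one resonance form) | CCCCCCCCCCCCCCCCCCCC(=C([O-])C([O-])=C)C(=O)C(=O)OCC.[K+].[K+] | intermediate
9 | dipotassium salt of 2,5-dihydroxy-3-nonadecyl-1,4-benzoquinone | CCCCCCCCCCCCCCCCCCCC1=C([O-])C(=O)C=C([O-])C1=O.[K+].[K+] | intermediate
10 | 2,5-dihydroxy-3-nonadecyl-1,4-benzoquinone | CCCCCCCCCCCCCCCCCCCC1=C(O)C(=O)C=C(O)C1=O | intermediate
11 | Irisoquin C (2-hydroxy-5-methoxy-3-nonadecyl-1,4-benzoquinone) | CCCCCCCCCCCCCCCCCCCC1=C(O)C(=O)C=C(OC)C1=O | target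

**Step count and risks**
Total step count: 3. Longest linear sequence: 3.

Steps most likely to fail:

Step 2. The enolate may add in conjugate fashion to the acrylate carbon of 5 instead of acylating. Silyl transfer between the partners may also scramble their roles and open homo-condensation. The sequence may stall after the first acylation if the silyl group is not removed. The fallback uses known chemistry, sets out from 1 and returns at 10. Dehydrobromination of 1 (KOtBu, THF/DMSO, 50 °C) should give eicos-1-ene F1. Ozonolysis (O3, CH2Cl2, −78 °C; then PPh3) should give nonadecanal F2. Three-component reductive alkylation of purchased 2,5-dihydroxy-1,4-benzoquinone with F2 and diethyl 2,6-dimethyl-1,4-dihydropyridine-3,5-dicarboxylate (Hantzsch ester), L-proline (cat.), CH2Cl2, 23 °C, should then give 10 by Knoevenagel condensation and hydride transfer to the quinone methide.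

Step 3. Etherification may run on to the dimethyl ether or occur in part at the hindered C2 hydroxyl. The fallback sets out from 10 and returns at 11. Exhaustive methylation (Me2SO4, K2CO3, acetone, reflux) should give 2,5-dimethoxy-3-nonadecyl-1,4-benzoquinone F3. Selective acid hydrolysis of the more hindered C2 methoxy group (70% HClO4, dioxane, 23 °C) should then give 11.

Step 1. A second Grignard addition to the keto ester and Wurtz homocoupling during magnesium insertion may erode the keto ester. The fallback sets out from 1 and returns at 4. Alkylation of the sodium salt of ethyl 1,3-dithiane-2-carboxylate with 1 (NaH, DMF/toluene, 23 °C) should give ethyl 2-eicosyl-1,3-dithiane-2-carboxylate F4. Oxidative cleavage of the dithioacetal (PhI(OCOCF3)2, MeCN/H2O, 0 °C) should then give 4.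

**Further compounds**
F1 | step 2 | eicos-1-ene | C=CCCCCCCCCCCCCCCCCCC
F2 | step 2 | nonadecanal | CCCCCCCCCCCCCCCCCCC=O
F3 | step 3 | 2,5-dimethoxy-3-nonadecyl-1,4-benzoquinone | CCCCCCCCCCCCCCCCCCCC1=C(OC)C(=O)C=C(OC)C1=O
F4 | step 1 | ethyl 2-eicosyl-1,3-dithiane-2-carboxylate | CCCCCCCCCCCCCCCCCCCCC1(C(=O)OCC)SCCCS1
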